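## Retrosynthetic overview

1. Target ⇒ cis-fused cyclobutanone + internal alkyne. The cyclohexenone ring is made last by a nickel-catalysed two-carbon ring expansion (alkyne insertion into the acyl–CH2 bond), which also joins the two halves.
2. Cyclobutanone ⇒ meso oxaspiropentane by a catalytic desymmetrising semipinacol 1,2-shift (three- to four-membered ring) that sets both quaternary methyl centres. The spiro-epoxide comes from 1,2-dimethylcyclopentene and 1,1-dichloroethane via a methylenecyclopropane.
3. Alkyne ⇒ propargyl chroman + 2,2-dimethyloxirane; propargyl chroman ⇒ chromanylacetic ester (one-pot reduction and Ohira–Bestmann homologation).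
4. Ester ⇒ phenol carrying a 3-methylbut-3-enyl arm, by enantioselective domino Wacker cyclisation–carbonylation (pyran ring and C2 centre). Phenol ⇒ o-cresol, methanol, methyl vinyl ketone and a methylene Wittig reagent.
5. Ring order: arene (bought) → pyran ring; cyclopentane (bought) → cyclopropane → cyclobutanone → cyclohexenone.

Assumption: the facial sense of (S,S)-Bn-BOXAX in step 4 is taken to give the configuration drawn; should it prove opposite, the mirror-image ligand is used. The enantiomer of the IDPi acid in step 10 is chosen so that the (1S,5S) ketone is formed.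

## Route

Step 1
Reactants: 1 2-methylphenol (o-cresol)
Product: 3 4-methoxy-2-methylphenol, via quinone monoketal 2 (not isolated)
Conditions: PhI(OAc)2 (2.1 equiv), MeOH, 0 °C; then Zn dust, AcOH, rt (one pot)
Reagents that add atoms: methanol, SMILES CO
Why: Hypervalent-iodine oxidative dearomatisation of the para-unsubstituted phenol in methanol gives the para-quinone monoketal, which zinc in acetic acid reductively aromatises with loss of one methoxide, leaving OMe para to OH (phenol oxidation followed by reductive aromatisation).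

Step 2
Reactants: 3 4-methoxy-2-methylphenol; 4 but-3-en-2-one
Product: 5 6-methoxy-2,8-dimethyl-3,4-dihydro-2H-chromen-2-ol (racemic lactol)
Conditions: 4 (1.3 equiv), sulfonic acid resin (Amberlyst 15), toluene, 50 °C
Reagents that add atoms: none
Why: Brønsted-acid Friedel–Crafts conjugate addition of the electron-rich phenol to the enone at the free position ortho to OH (para is blocked), followed by hemiketalisation that traps this regioisomer as the chromanol; no stereocentre of the target is set here.

Step 3
Reactants: 5 6-methoxy-2,8-dimethyl-3,4-dihydro-2H-chromen-2-ol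
Product: 6 4-methoxy-2-methyl-6-(3-methylbut-3-en-1-yl)phenol
Conditions: Ph3PCH3Br (3 equiv), KOtBu (3 equiv), THF, 0 °C → reflux
Reagents that add atoms: methyltriphenylphosphonium bromide, SMILES C[P+](c1ccccc1)(c1ccccc1)c1ccccc1.[Br-]
Why: Wittig methylenation of the ring-opened keto tautomer of the lactol (the excess ylide also deprotonates the phenol) gives the 1,1-disubstituted alkene.

Step 4
Reactants: 6 4-methoxy-2-methyl-6-(3-methylbut-3-en-1-yl)phenol
Product: 7 methyl [(2S)-6-methoxy-2,8-dimethyl-3,4-dihydro-2H-chromen-2-yl]acetate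
Conditions: Pd(OCOCF3)2 (5 mol%), (S,S)-Bn-BOXAX (20 mol%), p-benzoquinone (4 equiv), CO (1 atm), MeOH, rt
Reagents that add atoms: carbon monoxide, SMILES [C-]#[O+]; methanol, SMILES CO
Why: Enantioselective domino Wacker cyclisation–methoxycarbonylation, in which BOXAX-ligated divalent palladium selects one enantiotopic alkene face in the 6-exo oxypalladation (setting quaternary C2 as S), the neopentyl alkylpalladium without β-hydrogen is captured by CO and methanol, and benzoquinone reoxidises zerovalent palladium.

Step 5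
Reactants: 7 methyl [(2S)-6-methoxy-2,8-dimethyl-3,4-dihydro-2H-chromen-2-yl]acetate
Product: 10 (2S)-6-methoxy-2,8-dimethyl-2-(prop-2-yn-1-yl)chroman, via aluminium hemiacetal 8 (not isolated), via aldehyde 9 (not isolated)
Conditions: i-Bu2AlH (1.05 equiv), CH2Cl2, −78 °C; then MeOH, K2CO3, dimethyl (1-diazo-2-oxopropyl)phosphonate, −78 °C → rt
Reagents that add atoms: dimethyl (1-diazo-2-oxopropyl)phosphonate, SMILES CC(=O)C(=[N+]=[N-])P(=O)(OC)OC
Why: Low-temperature hydride reduction stops at the aluminium hemiacetal, which releases the aldehyde on methanolysis for in situ Ohira–Bestmann (Seyferth–Gilbert) homologation to the terminal alkyne, and the non-enolisable quaternary centre is untouched.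

Step 6
Reactants: 10 (2S)-6-methoxy-2,8-dimethyl-2-(prop-2-yn-1-yl)chroman; 11 2,2-dimethyloxirane
Product: 13 6-[(2S)-6-methoxy-2,8-dimethyl-3,4-dihydro-2H-chromen-2-yl]-2-methylhex-4-yn-2-ol, via lithium acetylide 12 (not isolated)
Conditions: n-BuLi (1.05 equiv), THF, −78 °C; then BF3·OEt2 (1.1 equiv), 11 (1.5 equiv), −78 °C
Reagents that add atoms: none
Why: BF3-assisted opening of the 1,1-disubstituted epoxide by the lithium acetylide at its unhindered CH2 terminus (Yamaguchi alkynylation) gives the homopropargylic tertiary alcohol.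

Step 7
Reactants: 14 1,2-dimethylcyclopent-1-ene; 15 1,1-dichloroethane
Product: 17 (1R,5S)-6-chloro-1,5,6-trimethylbicyclo[3.1.0]hexane (meso; both C6 epimers), via carbenoid 16 (not isolated)
Conditions: n-BuLi (2 equiv) added slowly to 14 (1 equiv) and 15 (2 equiv), Et2O, −35 °C
Reagents that add atoms: none
Why: α-Elimination of lithiated 1,1-dichloroethane gives a chloro(methyl)carbenoid that cyclopropanates the electron-rich tetrasubstituted alkene stereospecifically, so the ring fusion is cis and the product is meso (carbenoid [2+1] cyclopropanation).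

Step 8
Reactants: 17 (1R,5S)-6-chloro-1,5,6-trimethylbicyclo[3.1.0]hexane
Product: 18 (1R,5S)-1,5-dimethyl-6-methylidenebicyclo[3.1.0]hexane (meso)
Conditions: KOtBu (2 equiv), DMSO, rt → 50 °C
Reagents that add atoms: none
Why: E2 dehydrochlorination can only run towards the C6 methyl group because both ring neighbours are quaternary, giving the methylenecyclopropane.

Step 9
Reactants: 18 (1R,5S)-1,5-dimethyl-6-methylidenebicyclo[3.1.0]hexane
Product: 19 (1R,5S)-1,5-dimethylspiro[bicyclo[3.1.0]hexane-6,2'-oxirane] (meso; both spiro epimers)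
Conditions: dimethyldioxirane (acetone solution, 1.2 equiv), −20 °C → 0 °C
Reagents that add atoms: dimethyldioxirane, SMILES CC1(C)OO1
Why: Neutral dioxirane epoxidation of the strained exocyclic alkene gives the acid-sensitive oxaspiropentane without rearranging it, and both spiro epimers are meso and converge in the next step.

Step 10
Reactants: 19 (1R,5S)-1,5-dimethylspiro[bicyclo[3.1.0]hexane-6,2'-oxirane]
Product: 20 (1S,5S)-1,5-dimethylbicyclo[3.2.0]heptan-6-one
Conditions: IDPi acid (imidodiphosphorimidate from two like-configured 3,3'-bis[3,5-bis(trifluoromethyl)phenyl]-BINOL units, N-triflyl on both phosphorus atoms; 3 mol%; the enantiomer that gives 20), toluene, −60 °C → −40 °C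
Reagents that add atoms: none
Why: Proposed new method: protonation of the epoxide by the confined chiral acid opens the CH2–O bond to a cyclopropylcarbinyl cation/cyclopropanol ion pair held in the chiral anion pocket, the anion decides which of the two enantiotopic cyclopropane bonds (C6–C1 or C6–C5) migrates to the CH2 terminus, and this single desymmetrising semipinacol 1,2-shift expands the three- to the four-membered ring and sets both quaternary centres (1S,5S) with retention at the migrating carbon; the closest known reactions are the racemic halide- or acid-promoted oxaspiropentane-to-cyclobutanone rearrangement and confined-acid-catalysed asymmetric Wagner–Meerwein and semipinacol shifts of aliphatic cations.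

Step 11
Reactants: 20 (1S,5S)-1,5-dimethylbicyclo[3.2.0]heptan-6-one; 13 6-[(2S)-6-methoxy-2,8-dimethyl-3,4-dihydro-2H-chromen-2-yl]-2-methylhex-4-yn-2-ol
Product: 21 (3aS,7aS)-5-(2-hydroxy-2-methylpropyl)-6-{[(2S)-6-methoxy-2,8-dimethyl-3,4-dihydro-2H-chromen-2-yl]methyl}-3a,7a-dimethyl-1,2,3,3a,7,7a-hexahydro-4H-inden-4-one (CNP0224132.2)
Conditions: Ni(cod)2 (10 mol%), PCy3 (20 mol%), 20 (1.5 equiv), toluene, 100 °C, 13 added over 2 h
Reagents that add atoms: none
Why: Zerovalent nickel couples the strained ketone and the alkyne oxidatively to an oxanickelacyclopentene, β-carbon elimination cleaves the less hindered acyl–CH2 bond and C–C reductive elimination closes the cyclohexenone (formal [4+2] ring expansion by alkyne insertion into a cyclobutanone); the carbonyl carbon is expected to bond to the alkyne carbon carrying the smaller, hydrogen-bond-donating hydroxyalkyl arm, leaving the bulkier chromanylmethyl arm on the nickel-bound carbon, and no stereocentre is touched.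

## Compound list

1 | 2-methylphenol (o-cresol) | Cc1ccccc1O | starting material
2 | 4,4-dimethoxy-2-methylcyclohexa-2,5-dien-1-one (quinone monoketal) | COC1(OC)C=CC(=O)C(C)=C1 | intermediate (not isolated)
3 | 4-methoxy-2-methylphenol | COc1ccc(O)c(C)c1 | intermediate
4 | but-3-en-2-one (methyl vinyl ketone) | CC(=O)C=C | starting material
5 | 6-methoxy-2,8-dimethyl-3,4-dihydro-2H-chromen-2-ol (racemic lactol; ring-closed tautomer of 4-(2-hydroxy-5-methoxy-3-methylphenyl)butan-2-one) | COc1cc(C)c2OC(C)(O)CCc2c1 | intermediate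
6 | 4-methoxy-2-methyl-6-(3-methylbut-3-en-1-yl)phenol | COc1cc(C)c(O)c(CCC(C)=C)c1 | intermediate
7 | methyl [(2S)-6-methoxy-2,8-dimethyl-3,4-dihydro-2H-chromen-2-yl]acetate | COc1cc(C)c2c(c1)CC[C@@](C)(CC(=O)OC)O2 | intermediate
8 | {1-methoxy-2-[(2S)-6-methoxy-2,8-dimethyl-3,4-dihydro-2H-chromen-2-yl]ethoxy}bis(2-methylpropyl)alumane (aluminium hemiacetal, both epimers at the hemiacetal carbon) | COc1cc(C)c2c(c1)CC[C@@](C)(CC(OC)O[Al](CC(C)C)CC(C)C)O2 | intermediate (not isolated)
9 | [(2S)-6-methoxy-2,8-dimethyl-3,4-dihydro-2H-chromen-2-yl]acetaldehyde | COc1cc(C)c2c(c1)CC[C@@](C)(CC=O)O2 | intermediate (not isolated)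
10 | (2S)-6-methoxy-2,8-dimethyl-2-(prop-2-yn-1-yl)chroman | COc1cc(C)c2c(c1)CC[C@@](C)(CC#C)O2 | intermediate
11 | 2,2-dimethyloxirane | CC1(C)CO1 | starting material
12 | lithium acetylide of 10 | COc1cc(C)c2c(c1)CC[C@@](C)(CC#C[Li])O2 | intermediate (not isolated)
13 | 6-[(2S)-6-methoxy-2,8-dimethyl-3,4-dihydro-2H-chromen-2-yl]-2-methylhex-4-yn-2-ol | COc1cc(C)c2c(c1)CC[C@@](C)(CC#CCC(C)(C)O)O2 | intermediate
14 | 1,2-dimethylcyclopent-1-ene | CC1=C(C)CCC1 | starting material
15 | 1,1-dichloroethane | CC(Cl)Cl | starting material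
16 | 1,1-dichloroethyllithium (carbenoid) | CC(Cl)(Cl)[Li] | intermediate (not isolated)
17 | (1R,5S)-6-chloro-1,5,6-trimethylbicyclo[3.1.0]hexane (meso; both C6 epimers) | CC1(Cl)[C@@]2(C)CCC[C@@]12C | intermediate
18 | (1R,5S)-1,5-dimethyl-6-methylidenebicyclo[3.1.0]hexane (meso) | C=C1[C@@]2(C)CCC[C@@]12C | intermediate
19 | (1R,5S)-1,5-dimethylspiro[bicyclo[3.1.0]hexane-6,2'-oxirane] (meso; both spiro epimers) | C1OC12[C@@]3(C)CCC[C@@]23C | intermediate
20 | (1S,5S)-1,5-dimethylbicyclo[3.2.0]heptan-6-one | O=C1[C@@]2(C)CCC[C@@]2(C)C1 | intermediate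
21 | (3aS,7aS)-5-(2-hydroxy-2-methylpropyl)-6-{[(2S)-6-methoxy-2,8-dimethyl-3,4-dihydro-2H-chromen-2-yl]methyl}-3a,7a-dimethyl-1,2,3,3a,7,7a-hexahydro-4H-inden-4-one | COc1cc(C)c2c(c1)CC[C@@](C)(CC1=C(CC(C)(C)O)C(=O)[C@@]3(C)CCC[C@@]3(C)C1)O2 | target

## Step count and risks

Total step count: 11 (six to alkyne 13, four to cyclobutanone 20, one union). Longest linear sequence: 7 steps (steps 1–6, then step 11).

The three steps most likely to fail:

**Step 10 (the proposed new step).** The risks are insufficient discrimination of the two enantiotopic cyclopropane bonds, a racemic background rearrangement, and ionisation of the spiro C–O bond with cyclopropyl-to-allyl opening to cyclohexenyl products. The fallback uses known chemistry and sets out from 19. LiI (5 mol%) in CH2Cl2 at rt effects the known halide-catalysed oxaspiropentane-to-cyclobutanone rearrangement and gives the racemate, that is 20 together with its enantiomer (1R,5R)-1,5-dimethylbicyclo[3.2.0]heptan-6-one F1. A ketoreductase chosen from a commercial panel for (1R,5R)-selectivity (NADPH, glucose and glucose dehydrogenase, pH 7 buffer with 5% DMSO, 30 °C) then reduces only F1, to (1R,5R,6S)-1,5-dimethylbicyclo[3.2.0]heptan-6-ol F2. Unreacted ketone is separated from the alcohol on silica, and the route is rejoined at 20 (at most half of the material).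

**Step 11.** The risks are the orientation of the alkyne (its two arms are both CH2 groups on a fully substituted carbon, so the bias rests on size and on the hydroxyl hydrogen bond), slow oxidative cyclisation at the α-quaternary ketone, and protonolysis of the nickelacycle by the free hydroxyl. A smaller phosphine is the first lever. The fallback sets out from 20 and terminal alkyne 10 (step 6 is then not needed) and builds the enone in stages. The same Ni(cod)2/PCy3 insertion with a terminal alkyne puts hydrogen on the carbon that bonds to the carbonyl carbon and gives (3aS,7aS)-6-{[(2S)-6-methoxy-2,8-dimethyl-3,4-dihydro-2H-chromen-2-yl]methyl}-3a,7a-dimethyl-1,2,3,3a,7,7a-hexahydro-4H-inden-4-one F3. α-Iodination (I2, pyridine, cat. DMAP, CH2Cl2) gives the 5-iodo enone (3aS,7aS)-5-iodo-6-{[(2S)-6-methoxy-2,8-dimethyl-3,4-dihydro-2H-chromen-2-yl]methyl}-3a,7a-dimethyl-1,2,3,3a,7,7a-hexahydro-4H-inden-4-one F4. Stille coupling with tributyl(2-methylprop-2-en-1-yl)stannane (Pd2(dba)3, AsPh3, CuI, DMF, 60 °C) gives (3aS,7aS)-6-{[(2S)-6-methoxy-2,8-dimethyl-3,4-dihydro-2H-chromen-2-yl]methyl}-3a,7a-dimethyl-5-(2-methylprop-2-en-1-yl)-1,2,3,3a,7,7a-hexahydro-4H-inden-4-one F5. Mukaiyama hydration of the 1,1-disubstituted alkene (Co(acac)2, PhSiH3, O2, i-PrOH/THF, rt) then gives the tertiary alcohol, and the route is rejoined at 21.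

**Step 2.** The risks are competing C-alkylation ortho to the methoxy group, double alkylation, and polymerisation of the enone. The fallback sets out from 3 and fixes the position by chelation. Magnesium-mediated ortho-formylation (MgCl2, Et3N, paraformaldehyde, MeCN, reflux) gives 2-hydroxy-5-methoxy-3-methylbenzaldehyde F6. Claisen–Schmidt condensation with acetone (aq NaOH, rt) gives (E)-4-(2-hydroxy-5-methoxy-3-methylphenyl)but-3-en-2-one F7. Hydrogenation of the C=C bond (H2, Pd/C, EtOAc) gives the saturated keto-phenol, which closes to the lactol, and the route is rejoined at 5.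

## Further compounds

F1 | step 10 | (1R,5R)-1,5-dimethylbicyclo[3.2.0]heptan-6-one | O=C1[C@]2(C)CCC[C@]2(C)C1
F2 | step 10 | (1R,5R,6S)-1,5-dimethylbicyclo[3.2.0]heptan-6-ol | O[C@@H]1[C@]2(C)CCC[C@]2(C)C1
F3 | step 11 | (3aS,7aS)-6-{[(2S)-6-methoxy-2,8-dimethyl-3,4-dihydro-2H-chromen-2-yl]methyl}-3a,7a-dimethyl-1,2,3,3a,7,7a-hexahydro-4H-inden-4-one | COc1cc(C)c2c(c1)CC[C@@](C)(CC1=CC(=O)[C@@]3(C)CCC[C@@]3(C)C1)O2
F4 | step 11 | (3aS,7aS)-5-iodo-6-{[(2S)-6-methoxy-2,8-dimethyl-3,4-dihydro-2H-chromen-2-yl]methyl}-3a,7a-dimethyl-1,2,3,3a,7,7a-hexahydro-4H-inden-4-one | COc1cc(C)c2c(c1)CC[C@@](C)(CC1=C(I)C(=O)[C@@]3(C)CCC[C@@]3(C)C1)O2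
F5 | step 11 | (3aS,7aS)-6-{[(2S)-6-methoxy-2,8-dimethyl-3,4-dihydro-2H-chromen-2-yl]methyl}-3a,7a-dimethyl-5-(2-methylprop-2-en-1-yl)-1,2,3,3a,7,7a-hexahydro-4H-inden-4-one | COc1cc(C)c2c(c1)CC[C@@](C)(CC1=C(CC(C)=C)C(=O)[C@@]3(C)CCC[C@@]3(C)C1)O2
F6 | step 2 | 2-hydroxy-5-methoxy-3-methylbenzaldehyde | COc1cc(C)c(O)c(C=O)c1
F7 | step 2 | (E)-4-(2-hydroxy-5-methoxy-3-methylphenyl)but-3-en-2-one | COc1cc(C)c(O)c(/C=C/C(C)=O)c1
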